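Ring A is disconnected across C7–C8 and C4a–C8a. The route exploits its oxygen pattern: the prenyl-bearing C8 sits between the meta-related oxygens at C7 and C8a, while C5 and C6 carry adjacent oxygens. A single thermal benzannulation of 3-ethoxy-4-methoxycyclobutenone 4 with the prenyl-substituted siloxyalkyne 8 builds this hexasubstituted ring with its four oxygens as OH, OSi, OEt and OMe, leaving C4a as the only unsubstituted carbon. Ring C is then grown from C4a under non-acidic conditions (formylation, ynone closure to a chromone), the C5 ether is cleaved by chelation on the achiral chromone, and the lone (2S) centre is set last by enantioselective palladium-catalysed arylation.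

Key step: step 3

Assumption: the C2 centre of the target is read from the SMILES as (S); flavonoid numbering (O1, C2–C4, C4a, C5–C8, C8a) is used, and prenyl means 3-methylbut-2-en-1-yl.
Assumption: the sense of induction in step 10 is assigned by analogy with cyclic enones and should be confirmed on the first run; the antipodal ligand is equally available. (R)-t-BuPyOX is (R)-4-tert-butyl-2-(pyridin-2-yl)-4,5-dihydrooxazole.

Step 1
Reactants: 1 methoxyacetyl chloride; 2 ethoxyacetylene
Product: 4 3-ethoxy-4-methoxycyclobut-2-en-1-one (racemic), via methoxyketene 3 (not isolated)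
Conditions: Et3N, 2 (2 equiv), Et2O, slow addition of 1, 0 °C → rt
Reagents that add atoms: none
Why: Et3N dehydrochlorinates 1 to methoxyketene 3, which the excess ynol ether traps in a regiospecific ketene–alkyne [2+2] cycloaddition (ketene carbonyl carbon to the nucleophilic terminal alkyne carbon), the standard entry to 4-substituted 3-ethoxycyclobutenones, while slow addition keeps 3 dilute and limits its dimerisation.

Step 2
Reactants: 5 ethyl 4-methylpent-3-enoate
Product: 8 triisopropyl[(5-methylhex-4-en-1-yn-1-yl)oxy]silane, via lithium dibromoenolate 6 (not isolated), via lithium ynolate 7 (not isolated)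
Conditions: CH2Br2, lithium 2,2,6,6-tetramethylpiperidide, THF, −78 °C; then 5; LiN(SiMe3)2; n-BuLi, −78 → 0 °C; i-Pr3SiCl, −78 °C → rt
Reagents that add atoms: dibromomethane, BrCBr; chlorotriisopropylsilane, CC(C)[Si](Cl)(C(C)C)C(C)C
Why: Kowalski ester homologation, in which LiCHBr2 adds to the ester carbonyl, LiN(SiMe3)2 collapses the adduct to dibromo enolate 6, bromine–lithium exchange triggers 1,2-migration of the prenyl group to ynolate 7 and the hindered silyl chloride traps it on oxygen, the ester being added last to the preformed carbenoid so that carbonyl addition outruns deprotonation of the α-CH2.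

Step 3
Reactants: 4 3-ethoxy-4-methoxycyclobut-2-en-1-one; 8 triisopropyl[(5-methylhex-4-en-1-yn-1-yl)oxy]silane
Product: 13 5-ethoxy-6-methoxy-2-(3-methylbut-2-en-1-yl)-3-(triisopropylsilyloxy)phenol, via vinylketene 9 (not isolated), via vinylcyclobutenone 10 (not isolated), via dienylketene 11 (not isolated), via cyclohexadienone 12 (not isolated)
Conditions: 8 (1.2 equiv), toluene, 80 °C then 110 °C, sealed tube, argon
Reagents that add atoms: none
Why: Heating opens 4 by conrotatory 4π electrocyclic cleavage of C1–C4, the methoxy group turning outward, to vinylketene 9, whose ketene C=C adds [2+2] to the siloxyalkyne to give vinylcyclobutenone 10, and a second 4π opening gives dienylketene 11. Ring A is closed by 6π electrocyclisation of 11 (six-membered, disrotatory) to dienone 12, which enolises to the phenol; the net new bonds are C7–C8 and C4a–C8a. The closest known reaction is the Danheiser benzannulation of cyclobutenones with siloxyalkynes to resorcinol monosilyl ethers, of which only the dialkoxy substitution of 4 is an extension. No stereocentre is created, and the centres of 4, 10 and 12 vanish on aromatisation. The one selectivity needed is the regiochemistry of the [2+2] step, and polarity fixes it: the electrophilic ketene carbonyl carbon bonds to the nucleophilic, prenyl-bearing β-carbon of the ynol ether, so the prenyl carbon ends between the new C7 hydroxyl and the C8a silyl ether. The C4 methoxy group lowers the barrier of the first ring opening, and the slight excess of 8 limits acylation of 13 by 9.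

Step 4
Reactants: 13 5-ethoxy-6-methoxy-2-(3-methylbut-2-en-1-yl)-3-(triisopropylsilyloxy)phenol
Product: 14 [5-ethoxy-3,4-dimethoxy-2-(3-methylbut-2-en-1-yl)phenoxy]triisopropylsilane
Conditions: MeI, K2CO3, acetone, 50 °C
Reagents that add atoms: iodomethane, CI
Why: Williamson O-methylation of the only free hydroxyl (C7) under aprotic carbonate conditions to which the aryl triisopropylsilyl ether is inert.

Step 5
Reactants: 14 [5-ethoxy-3,4-dimethoxy-2-(3-methylbut-2-en-1-yl)phenoxy]triisopropylsilane
Product: 15 5-ethoxy-3,4-dimethoxy-2-(3-methylbut-2-en-1-yl)phenol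
Conditions: n-Bu4NF, AcOH, THF, 0 °C
Reagents that add atoms: none
Why: Fluoride cleaves the Si–O bond of the aryl silyl ether, and the acetic acid buffer delivers the neutral electron-rich phenol instead of its oxidation-prone phenoxide.

Step 6
Reactants: 15 5-ethoxy-3,4-dimethoxy-2-(3-methylbut-2-en-1-yl)phenol
Product: 16 6-ethoxy-2-hydroxy-4,5-dimethoxy-3-(3-methylbut-2-en-1-yl)benzaldehyde
Conditions: MgCl2, Et3N, (CH2O)n, MeCN, 80 °C; cold dilute aq. HCl work-up
Reagents that add atoms: paraformaldehyde (as formaldehyde), C=O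
Why: Casnati–Skattebøl ortho-formylation, in which the magnesium phenoxide delivers formaldehyde to the only free ortho carbon (C4a) and the resulting benzylic alkoxide is oxidised by hydride transfer to a second formaldehyde, all under basic conditions that cannot trigger acid cyclisation of the prenyl group onto the neighbouring hydroxyl.

Step 7
Reactants: 16 6-ethoxy-2-hydroxy-4,5-dimethoxy-3-(3-methylbut-2-en-1-yl)benzaldehyde; 17 ethynylmagnesium bromide
Product: 18 1-[6-ethoxy-2-hydroxy-4,5-dimethoxy-3-(3-methylbut-2-en-1-yl)phenyl]prop-2-yn-1-ol (racemic)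
Conditions: 17 (3 equiv), THF, 0 °C → rt; aq. NH4Cl
Reagents that add atoms: none
Why: Grignard 1,2-addition of the acetylide to the aldehyde after the first equivalent has deprotonated the phenol, giving a racemic carbinol centre that is removed by the oxidation in step 8.

Step 8
Reactants: 18 1-[6-ethoxy-2-hydroxy-4,5-dimethoxy-3-(3-methylbut-2-en-1-yl)phenyl]prop-2-yn-1-ol
Product: 20 5-ethoxy-6,7-dimethoxy-8-(3-methylbut-2-en-1-yl)-4H-chromen-4-one, via ynone 19 (not isolated)
Conditions: MnO2, CH2Cl2, rt; then K2CO3 (cat.), acetone, rt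
Reagents that add atoms: none
Why: MnO2 selectively oxidises the doubly activated benzylic–propargylic alcohol to ynone 19, whose phenoxide closes ring C by 6-endo-dig oxa-Michael addition to the terminal alkyne carbon, a standard route from 2-hydroxyaryl ynones to chromones.

Step 9
Reactants: 20 5-ethoxy-6,7-dimethoxy-8-(3-methylbut-2-en-1-yl)-4H-chromen-4-one
Product: 21 5-hydroxy-6,7-dimethoxy-8-(3-methylbut-2-en-1-yl)-4H-chromen-4-one
Conditions: MgI2·OEt2, toluene–THF, 80 °C; aq. NH4Cl
Reagents that add atoms: none
Why: Chelation-assisted ether cleavage in which magnesium bridges the C4 carbonyl and the peri C5 oxygen (the only ether that can chelate, twisted out of plane by the C6 methoxy group) and iodide removes the ethyl group by SN2 displacement, using a reagent known to spare prenyl groups in 5-alkoxy prenylflavonoids and running on the achiral chromone so that no stereocentre is exposed to Lewis acid.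

Step 10
Reactants: 21 5-hydroxy-6,7-dimethoxy-8-(3-methylbut-2-en-1-yl)-4H-chromen-4-one; 22 4-(tert-butyldimethylsilyloxy)phenylboronic acid
Product: 23 (2S)-2-[4-(tert-butyldimethylsilyloxy)phenyl]-5-hydroxy-6,7-dimethoxy-8-(3-methylbut-2-en-1-yl)-2,3-dihydro-4H-chromen-4-one
Conditions: Pd(OCOCF3)2 (5 mol %), (R)-t-BuPyOX (6 mol %), NH4PF6, H2O, 22 (2 equiv), ClCH2CH2Cl, 60 °C
Reagents that add atoms: none
Why: Asymmetric conjugate addition of an arylboronic acid to a chromone with a cationic divalent palladium–pyridinooxazoline catalyst (transmetalation, enantio-determining insertion of C2=C3 into the Pd–aryl bond with the tert-butyl group of the ligand shielding one face, protonolysis of the palladium enolate by water), where the (R) ligand is the mirror image of the one that gives (R) adducts of cyclic enones and should therefore set C2 as (S).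

Step 11
Reactants: 23 (2S)-2-[4-(tert-butyldimethylsilyloxy)phenyl]-5-hydroxy-6,7-dimethoxy-8-(3-methylbut-2-en-1-yl)-2,3-dihydro-4H-chromen-4-one
Product: 24 (2S)-5-hydroxy-2-(4-hydroxyphenyl)-6,7-dimethoxy-8-(3-methylbut-2-en-1-yl)-2,3-dihydro-4H-chromen-4-one
Conditions: KHF2, MeOH, rt
Reagents that add atoms: none
Why: Fluoride cleavage of the phenolic silyl ether with weakly acidic KHF2, which avoids the basic conditions that would racemise C2 by retro-oxa-Michael ring opening and leaves the methyl ethers and the prenyl group untouched.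

Compound list
1 | methoxyacetyl chloride | COCC(=O)Cl | starting material
2 | ethoxyacetylene (ethoxyethyne) | CCOC#C | starting material
3 | methoxyketene | COC=C=O | intermediate
4 | 3-ethoxy-4-methoxycyclobut-2-en-1-one (racemic) | CCOC1=CC(=O)C1OC | intermediate
5 | ethyl 4-methylpent-3-enoate | CCOC(=O)CC=C(C)C | starting material
6 | lithium 1,1-dibromo-5-methylhexa-1,4-dien-2-olate | [Li+].[O-]C(CC=C(C)C)=C(Br)Br | intermediate
7 | lithium 5-methylhex-4-en-1-yn-1-olate | [Li+].[O-]C#CCC=C(C)C | intermediate
8 | triisopropyl[(5-methylhex-4-en-1-yn-1-yl)oxy]silane | CC(C)=CCC#CO[Si](C(C)C)(C(C)C)C(C)C | intermediate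
9 | (3Z)-3-ethoxy-4-methoxybuta-1,3-dien-1-one | O=C=C/C(OCC)=C/OC | intermediate
10 | 4-[(Z)-1-ethoxy-2-methoxyethenyl]-2-(3-methylbut-2-en-1-yl)-3-(triisopropylsilyloxy)cyclobut-2-en-1-one (racemic) | O=C1C(CC=C(C)C)=C(O[Si](C(C)C)(C(C)C)C(C)C)C1/C(OCC)=C/OC | intermediate
11 | (3E,5Z)-5-ethoxy-6-methoxy-2-(3-methylbut-2-en-1-yl)-3-(triisopropylsilyloxy)hexa-1,3,5-trien-1-one | O=C=C(CC=C(C)C)/C(O[Si](C(C)C)(C(C)C)C(C)C)=C\C(OCC)=C\OC | intermediate
12 | 5-ethoxy-6-methoxy-2-(3-methylbut-2-en-1-yl)-3-(triisopropylsilyloxy)cyclohexa-2,4-dien-1-one (racemic) | O=C1C(CC=C(C)C)=C(O[Si](C(C)C)(C(C)C)C(C)C)C=C(OCC)C1OC | intermediate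
13 | 5-ethoxy-6-methoxy-2-(3-methylbut-2-en-1-yl)-3-(triisopropylsilyloxy)phenol | CCOc1cc(O[Si](C(C)C)(C(C)C)C(C)C)c(CC=C(C)C)c(O)c1OC | intermediate
14 | [5-ethoxy-3,4-dimethoxy-2-(3-methylbut-2-en-1-yl)phenoxy]triisopropylsilane | CCOc1cc(O[Si](C(C)C)(C(C)C)C(C)C)c(CC=C(C)C)c(OC)c1OC | intermediate
15 | 5-ethoxy-3,4-dimethoxy-2-(3-methylbut-2-en-1-yl)phenol | CCOc1cc(O)c(CC=C(C)C)c(OC)c1OC | intermediate
16 | 6-ethoxy-2-hydroxy-4,5-dimethoxy-3-(3-methylbut-2-en-1-yl)benzaldehyde | CCOc1c(C=O)c(O)c(CC=C(C)C)c(OC)c1OC | intermediate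
17 | ethynylmagnesium bromide | C#C[Mg]Br | starting material
18 | 1-[6-ethoxy-2-hydroxy-4,5-dimethoxy-3-(3-methylbut-2-en-1-yl)phenyl]prop-2-yn-1-ol (racemic) | CCOc1c(C(O)C#C)c(O)c(CC=C(C)C)c(OC)c1OC | intermediate
19 | 1-[6-ethoxy-2-hydroxy-4,5-dimethoxy-3-(3-methylbut-2-en-1-yl)phenyl]prop-2-yn-1-one | CCOc1c(C(=O)C#C)c(O)c(CC=C(C)C)c(OC)c1OC | intermediate
20 | 5-ethoxy-6,7-dimethoxy-8-(3-methylbut-2-en-1-yl)-4H-chromen-4-one | CCOc1c(OC)c(OC)c(CC=C(C)C)c2occc(=O)c12 | intermediate
21 | 5-hydroxy-6,7-dimethoxy-8-(3-methylbut-2-en-1-yl)-4H-chromen-4-one | COc1c(O)c2c(=O)ccoc2c(CC=C(C)C)c1OC | intermediate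
22 | 4-(tert-butyldimethylsilyloxy)phenylboronic acid | CC(C)(C)[Si](C)(C)Oc1ccc(B(O)O)cc1 | starting material
23 | (2S)-2-[4-(tert-butyldimethylsilyloxy)phenyl]-5-hydroxy-6,7-dimethoxy-8-(3-methylbut-2-en-1-yl)-2,3-dihydro-4H-chromen-4-one | COc1c(O)c2c(c(CC=C(C)C)c1OC)O[C@H](c1ccc(O[Si](C)(C)C(C)(C)C)cc1)CC2=O | intermediate
24 | (2S)-5-hydroxy-2-(4-hydroxyphenyl)-6,7-dimethoxy-8-(3-methylbut-2-en-1-yl)-2,3-dihydro-4H-chromen-4-one | COc1c(O)c2c(c(CC=C(C)C)c1OC)O[C@H](c1ccc(O)cc1)CC2=O | target

Total step count: 11. Longest linear sequence: 10 steps (step 1, then steps 3 to 11; step 2 is a one-step branch).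

Steps most likely to fail

Step 3. The donor-rich vinylketene 9 may oligomerise before it meets the alkyne, the cascade may stop at cyclobutenone 10, or phenol 13 may be acylated by 9. The fallback takes ring A from a preformed arene instead of building it. It sets out from no intermediate of the route (17 is its only numbered input) and comes back at 21. The sodium salt of commercial 3,4,5-trimethoxyphenol F1 (NaH, toluene) is C-prenylated with prenyl bromide at one of its two equivalent ortho carbons, the para position being blocked, to give 3,4,5-trimethoxy-2-(3-methylbut-2-en-1-yl)phenol F2. Magnesium-mediated formylation as in step 6 gives 2-hydroxy-4,5,6-trimethoxy-3-(3-methylbut-2-en-1-yl)benzaldehyde F3. Addition of 17 gives 1-[2-hydroxy-4,5,6-trimethoxy-3-(3-methylbut-2-en-1-yl)phenyl]prop-2-yn-1-ol F4. MnO2 oxidation gives 1-[2-hydroxy-4,5,6-trimethoxy-3-(3-methylbut-2-en-1-yl)phenyl]prop-2-yn-1-one F5, which closes with K2CO3 to 5,6,7-trimethoxy-8-(3-methylbut-2-en-1-yl)-4H-chromen-4-one F6. Chelation-assisted cleavage of the peri methyl ether with MgI2·OEt2 then gives 21.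

Step 10. The acidic, chelating 5-hydroxy-4-oxo unit may bind palladium or protonate the aryl–palladium species, so that protodeboronation outruns insertion into the electron-rich chromone. The fallback changes the order of events so that the catalyst meets only a fully etherified chromone. It sets out from 20 and comes back at 23. The same palladium-catalysed arylation with 22 on the ethyl ether gives (2S)-2-[4-(tert-butyldimethylsilyloxy)phenyl]-5-ethoxy-6,7-dimethoxy-8-(3-methylbut-2-en-1-yl)-2,3-dihydro-4H-chromen-4-one F7. Its C5 ethyl ether is then cleaved with MgI2·OEt2 at the lowest temperature that gives conversion, with the enantiomeric purity checked afterwards, to give 23.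

Step 2. The carbenoid base may deprotonate the allyl-activated α-CH2 of 5 instead of adding to the carbonyl, and the siloxyalkyne may be lost by hydrolysis on isolation. The fallback makes the ynolate by oxidation of an acetylide instead of by ester homologation. It sets out from 17 and commercial prenyl bromide and comes back at 7. Coupling with CuCl as catalyst in THF, where monovalent copper favours attack at the primary allylic carbon, gives 5-methylhex-4-en-1-yne F8. n-BuLi gives (5-methylhex-4-en-1-yn-1-yl)lithium F9. Oxidation with t-BuOOLi (from t-BuOOH and LiN(SiMe3)2) gives ynolate 7, which i-Pr3SiOTf traps as 8.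

Further compounds
F1 | step 3 | 3,4,5-trimethoxyphenol | COc1cc(O)cc(OC)c1OC
F2 | step 3 | 3,4,5-trimethoxy-2-(3-methylbut-2-en-1-yl)phenol | COc1cc(O)c(CC=C(C)C)c(OC)c1OC
F3 | step 3 | 2-hydroxy-4,5,6-trimethoxy-3-(3-methylbut-2-en-1-yl)benzaldehyde | COc1c(C=O)c(O)c(CC=C(C)C)c(OC)c1OC
F4 | step 3 | 1-[2-hydroxy-4,5,6-trimethoxy-3-(3-methylbut-2-en-1-yl)phenyl]prop-2-yn-1-ol (racemic) | COc1c(C(O)C#C)c(O)c(CC=C(C)C)c(OC)c1OC
F5 | step 3 | 1-[2-hydroxy-4,5,6-trimethoxy-3-(3-methylbut-2-en-1-yl)phenyl]prop-2-yn-1-one | COc1c(C(=O)C#C)c(O)c(CC=C(C)C)c(OC)c1OC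
F6 | step 3 | 5,6,7-trimethoxy-8-(3-methylbut-2-en-1-yl)-4H-chromen-4-one | COc1c(OC)c(OC)c(CC=C(C)C)c2occc(=O)c12
F7 | step 10 | (2S)-2-[4-(tert-butyldimethylsilyloxy)phenyl]-5-ethoxy-6,7-dimethoxy-8-(3-methylbut-2-en-1-yl)-2,3-dihydro-4H-chromen-4-one | COc1c(OCC)c2c(c(CC=C(C)C)c1OC)O[C@H](c1ccc(O[Si](C)(C)C(C)(C)C)cc1)CC2=O
F8 | step 2 | 5-methylhex-4-en-1-yne | C#CCC=C(C)C
F9 | step 2 | (5-methylhex-4-en-1-yn-1-yl)lithium | [Li]C#CCC=C(C)C
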